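## Structural features

Pseudopentafuhalol D (C30H22O17) is a linear chain of five benzene rings A–E joined only by four diaryl ether oxygens: A1–O–B1, B2–O–C1, C5–O–D1 and D2–O–E1. It has thirteen free phenolic hydroxyls, no C–C bond between rings and no stereocentre. Ring A is a 2,4,6-trihydroxyphenyl group bound through A1. Ring B carries aryloxy groups on the neighbouring carbons B1 and B2, hydroxyls at B3 and B5, and hydrogen at B4 and B6. Ring C carries aryloxy groups at C1 and C5 and hydroxyls at C3 and C4; ring D carries aryloxy groups at D1 and D2 and hydroxyls at D3, D4 and D5; ring E is a 3,4,5-trihydroxyphenyl group bound through E1. The catechol, pyrogallol and hydroxyquinol units oxidise readily to quinones, above all in base, so the free phenols can only be released in the last step. With seventeen oxygens on thirty carbons no late differentiation of hydroxyls is possible, so every oxygen has to be placed by construction. The real difficulty is the ether bonds at carbons flanked by oxygen on electron-rich rings, and it peaks at ring B: A1–O–B1 has three ortho substituents (A2, A6, B2), and B2–O–C1 sits between the oxygens at B1 and B3. The feature exploited is that ring B divides into three two-carbon units, each with one oxygen at the oxidation level of a ketene or an ynol ether: B2–B3 (an aryloxyketene, B3 the carbonyl, B2 bearing O–ring C), B1–B6 (an aryl ethynyl ether with ring A on the oxygen) and B5–B4 (an alkoxyacetylene).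

## Logic of the disconnections

29 to 28. The twelve O–alkyl bonds (eleven O–CH3, one O–CH2CH3 at B5) are cut. The polyphenol is too easily oxidised to be carried through any step, whereas small alkyl ethers survive organolithium, peracid, copper catalysis and heat. The demand on the forward step is exhaustive dealkylation that leaves the four diaryl ether bonds intact, with oxygen-free isolation.

28 to 22 and 23. Ring B is unmade by cutting B3–B4 and B5–B6, the bonds that insert the two-carbon unit B4–B5 of 23, and by re-folding B2–B3 into a four-membered ring. Ring B holds both crowded ethers; once it is opened, the ether at B1 becomes an enol ether oxygen of a vinylogous ester and the ether at B2 an α-aryloxy ketone oxygen. The gain is that neither of the two most hindered aryl–O bonds has to be formed on an aromatic carbon, and that the 1,2,3,5 oxygen pattern of ring B follows from the mechanism. The forward step must open 22 thermally and take up 23 with one orientation only.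

22 to 12 and 19. The four-membered ring is cut at C1–C2 and C3–C4, a retro-[2+2] into the aryloxyketene 21 (from 12 through 20) and the ynol ether 19. The two ring-B ethers are now an aryloxyacetic acid and an aryl ethynyl ether, both made by attack of a phenoxide on a small unhindered carbon electrophile. The forward step must generate 21 slowly in the presence of 19; the orientation is fixed by the polarity of both partners.

19 to 13 and 14. The O–C(sp) bond is cut, through 16 and the transient 15, 17 and 18. The 2,6-disubstituted phenol 13, a poor partner in any arylation, only has to add to a linear two-carbon electrophile. The forward steps need low temperature so that lithiation of the ring does not compete.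

12 to 9 and 10. The O–CH2 bond is cut (through 11). The forward step is an ordinary phenol alkylation, which 9 allows because it has a single free hydroxyl with two unsubstituted ortho positions.

9 to 5 and 6. The C1 hydroxyl of ring C is traced back to a formyl group (7, through 8), and the C5–O–D1 ether is cut. The formyl group activates the bromide of 6 for the coupling and is then exchanged for oxygen, so each oxygen is placed without any hydroxyl differentiation. The forward demand is a copper-catalysed coupling of a phenol and a bromide that each have one ortho substituent.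

5 to 1 and 2. By the same logic the D1 hydroxyl comes from the formyl group of 3 (through 4), and the D2–O–E1 ether is cut. The ortho formyl group of 2 activates a bromide flanked on both sides, and the nucleophile 1 is unhindered. All three rings of 9 thus come from three commercial arenes.

## Other disconnections considered

Alternative 1: This is the first plan that comes to mind: cut the aryl–O bonds one at a time and form each by an Ullmann coupling. The forward key step would be copper-catalysed coupling of phenol 9 with the ring A–B bromide A1 (2-bromo-1,5-dimethoxy-3-(2,4,6-trimethoxyphenoxy)benzene) to give the tridecamethyl ether A2, followed by demethylation. The chosen plan is preferred on structural and mechanistic grounds. A1 is an electron-rich bromide flanked by two oxygens, the class in which copper-mediated substitution is slowest and hydrodehalogenation competes. A1 itself requires arylation of the 2,6-disubstituted phenol 13. An activating formyl group can be placed next to only one of the two neighbouring positions B1 and B2. The chosen plan forms both bonds at unhindered sp3 or sp carbon instead.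

Alternative 2: Cut A1–O–B1 and a B2–heteroatom bond at an aryne. The silyl triflate A3 (3,5-dimethoxy-2-(trimethylsilyl)phenyl trifluoromethanesulfonate) would give 3,5-dimethoxybenzyne A4 with fluoride. The phenoxide of 13 should add at the aryne carbon remote from the flanking methoxy group (future B1), because that methoxy group stabilises the developing aryl anion at B2 inductively and the distorted aryne is more electrophilic at B1. An iodine electrophile would then capture the anion to give the iodide A5 (2-iodo-1,5-dimethoxy-3-(2,4,6-trimethoxyphenoxy)benzene). The chosen plan is preferred because the aryne makes only one of the two C–O bonds. No aryloxy electrophile is available for the anion, and proton transfer from any phenol present competes with iodination. A5 must still be coupled with 9 at the carbon flanked by two oxygens, the same worst case as in Alternative 1.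

Alternative 3: Fold ring A as in its biosynthesis, cutting A2–A3 and A5–A6. Dimethyl 3-oxopentanedioate would be C-acylated twice (Claisen) by the aryloxymalonate A6 to give the phloroglucinol diester A7, followed by saponification and double decarboxylation. The chosen plan is preferred because ring A is terminal, so this key step settles only the A1–O–B1 bond. A6 presupposes a B–C–D–E phenol free only at B1, and therefore a conventional coupling for the crowded B2–O–C1 bond. The ester removal adds two steps under conditions that electron-rich phloroglucinols tolerate poorly.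

Key step: step 9

Remarks. ArA = 2,4,6-trimethoxyphenyl. ArCDE = 3,4-dimethoxy-5-[3,4,5-trimethoxy-2-(3,4,5-trimethoxyphenoxy)phenoxy]phenyl. Compounds 1, 2, 6, 10, 13, 14 and 23 are taken as purchasable (23 as a solution in hexanes). The target is achiral; the sp3 centres of 22, 25 and 27 are racemic and are erased on aromatisation.

## Steps

Step 1
Reactants: 1 3,4,5-trimethoxyphenol; 2 2-bromo-3,4,5-trimethoxybenzaldehyde
Product: 3 3,4,5-trimethoxy-2-(3,4,5-trimethoxyphenoxy)benzaldehyde
Conditions: CuI (10 mol %), N,N-dimethylglycine (30 mol %), Cs2CO3, 1,4-dioxane, 100 °C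
Reagents that add atoms: none
Why: Ullmann diaryl ether synthesis; the ortho formyl group activates the doubly flanked bromide of 2 and the phenoxide of 1 is unhindered, so the D2–O–E1 bond should form here, and the formyl group is the latent D1 oxygen.

Step 2
Reactants: 3 3,4,5-trimethoxy-2-(3,4,5-trimethoxyphenoxy)benzaldehyde
Product: 5 3,4,5-trimethoxy-2-(3,4,5-trimethoxyphenoxy)phenol, via aryl formate 4 (not isolated)
Conditions: mCPBA, CH2Cl2, 0 °C to rt; then K2CO3 (cat.), MeOH, rt
Reagents that add atoms: mCPBA (3-chloroperoxybenzoic acid), OOC(=O)c1cccc(Cl)c1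
Why: Dakin-type Baeyer–Villiger oxidation; in the Criegee intermediate the electron-rich aryl group (ortho aryloxy, para methoxy) should migrate in preference to hydride to give formate 4, and methanolysis frees the D1 phenol as the only hydroxyl of 5.

Step 3
Reactants: 5 3,4,5-trimethoxy-2-(3,4,5-trimethoxyphenoxy)phenol; 6 3-bromo-4,5-dimethoxybenzaldehyde
Product: 7 3,4-dimethoxy-5-[3,4,5-trimethoxy-2-(3,4,5-trimethoxyphenoxy)phenoxy]benzaldehyde
Conditions: CuI (10 mol %), N,N-dimethylglycine (30 mol %), Cs2CO3, 1,4-dioxane, 100 °C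
Reagents that add atoms: none
Why: Ullmann diaryl ether synthesis between a phenol with one ortho substituent and a bromide with one ortho methoxy group that the meta formyl group makes less electron-rich; 5 has one hydroxyl and 6 one halogen, so only the C5–O–D1 bond can form.

Step 4
Reactants: 7 3,4-dimethoxy-5-[3,4,5-trimethoxy-2-(3,4,5-trimethoxyphenoxy)phenoxy]benzaldehyde
Product: 9 3,4-dimethoxy-5-[3,4,5-trimethoxy-2-(3,4,5-trimethoxyphenoxy)phenoxy]phenol (ArCDE–OH), via aryl formate 8 (not isolated)
Conditions: mCPBA, CH2Cl2, 0 °C to rt; then K2CO3 (cat.), MeOH, rt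
Reagents that add atoms: mCPBA (3-chloroperoxybenzoic acid), OOC(=O)c1cccc(Cl)c1
Why: Dakin-type Baeyer–Villiger oxidation as in step 2, with aryl migration assisted by the para methoxy group as in other 3,4,5-trialkoxybenzaldehydes; the new C1 hydroxyl is the only free phenol and has two unsubstituted ortho positions.

Step 5
Reactants: 9 ArCDE–OH; 10 methyl bromoacetate
Product: 12 2-(ArCDE-oxy)acetic acid, via methyl ester 11 (not isolated)
Conditions: K2CO3, acetone, reflux; then LiOH, THF/MeOH/H2O, rt; aq. HCl to pH 2
Reagents that add atoms: lithium hydroxide, [Li+].[OH-]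
Why: Williamson ether synthesis (SN2 of an unhindered phenoxide on a primary α-bromo ester) followed by saponification; this O–CH2 bond is the future B2–O–C1 ether, made here without any steric problem.

Step 6
Reactants: 13 2,4,6-trimethoxyphenol; 14 trichloroethylene
Product: 16 2-[(E)-1,2-dichloroethenyl]oxy-1,3,5-trimethoxybenzene, via dichloroacetylene 15 (not isolated)
Conditions: K2CO3, DMF, 70 °C
Reagents that add atoms: none
Why: The base converts 14 into 15 by β-elimination and the phenoxide of 13 adds to this small linear electrophile in anti fashion, which gives the (E)-dichlorovinyl ether; the two ortho methoxy groups that would cripple an arylation hardly hinder attack on an sp carbon, and this O–C bond is the future A1–O–B1 ether.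

Step 7
Reactants: 16 2-[(E)-1,2-dichloroethenyl]oxy-1,3,5-trimethoxybenzene
Product: 19 2-(ethynyloxy)-1,3,5-trimethoxybenzene (ArA–O–C≡CH), via chloroethynyl ether 17 (not isolated), via lithium acetylide 18 (not isolated)
Conditions: n-BuLi (2.2 equiv), Et2O, −78 to −40 °C; then H2O, −78 °C
Reagents that add atoms: none
Why: Standard conversion of a dichlorovinyl ether into an ynol ether: dehydrochlorination to 17, chlorine–lithium exchange to 18 and protonation; at −78 °C these steps should outrun lithiation of the ring between the methoxy groups, and 19 is kept cold in solution and used at once because aryl ethynyl ethers polymerise.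

Step 8
Reactants: 12 2-(ArCDE-oxy)acetic acid; 19 ArA–O–C≡CH
Product: 22 4-(ArCDE-oxy)-3-(ArA-oxy)cyclobut-2-en-1-one (racemic), via acid chloride 20 (not isolated), via aryloxyketene 21 (not isolated)
Conditions: (COCl)2, DMF (cat.), CH2Cl2, 0 °C to rt, concentrate; then slow addition to 19 (1.5 equiv), Et3N, MeCN, rt to 40 °C
Reagents that add atoms: none
Why: Dehydrochlorination of 20 gives aryloxyketene 21 (as in Staudinger reactions), which ynol ether 19 should trap in a [2+2] cycloaddition; the CH terminus of 19 bonds to the ketene carbonyl carbon and its oxygen-bearing carbon to the ketene α-carbon, so only the 3-aryloxy-4-aryloxy isomer can form, and slow addition keeps 21 dilute against dimerisation.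

Step 9
Reactants: 22 4-(ArCDE-oxy)-3-(ArA-oxy)cyclobut-2-en-1-one; 23 ethoxyacetylene
Product: 28 5-ethoxy-2-(ArCDE-oxy)-3-(ArA-oxy)phenol, via vinylketene 24 (not isolated), via alkenylcyclobutenone 25 (not isolated), via dienylketene 26 (not isolated), via cyclohexadienone 27 (not isolated)
Conditions: 23 (5 equiv), toluene, 80 °C, sealed tube; then 110 °C
Reagents that add atoms: none
Why: Danheiser benzannulation, a cascade of four pericyclic reactions of a cyclobutenone with an ynol ether. Thermal conrotatory 4π ring opening of 22 cleaves the C1–C4 bond, the C4 aryloxy donor rotating outward, and gives vinylketene 24 reversibly. The ketene C=C bond of 24 then undergoes a [2+2] cycloaddition with 23 in which the nucleophilic CH terminus of 23 (future B4) attacks the ketene carbonyl carbon (future B3) and the oxygen-bearing carbon of 23 (future B5) bonds to the ketene α-carbon (future B6), which gives 25. A second 4π opening of 25 gives dienylketene 26, and a disrotatory 6π electrocyclisation closes ring B by forming the B2–B3 bond; tautomerisation of cyclohexadienone 27 to phenol 28 makes the sequence irreversible. Ring B is thus assembled from three two-carbon units (B2–B3 from 12, B1–B6 from 19, B4–B5 from 23) with the aryloxy groups at B1 and B2 already in place, so neither crowded diaryl ether bond is made on an aromatic carbon. The only selectivity needed is the orientation of 23, and it is secured by the polarity of ketene and ynol ether, which in every benzannulation of this type places the alkoxy group meta to the new hydroxyl. The sp3 centres of 22, 25 and 27 are racemic and transient, so no stereocontrol is required. Closure of ketene 24 or 26 onto an aryl ring is excluded for ring A, whose ortho positions are both substituted, and would need a seven-membered transition state for ring C.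

Step 10
Reactants: 28 5-ethoxy-2-(ArCDE-oxy)-3-(ArA-oxy)phenol
Product: 29 pseudopentafuhalol D
Conditions: BBr3 (excess), CH2Cl2, −78 °C to rt; then H2O/MeOH, 0 °C, under argon
Reagents that add atoms: none
Why: Lewis acid dealkylation of aryl alkyl ethers: BBr3 coordinates each ether oxygen and bromide attacks the methyl or ethyl carbon by SN2, a path that is closed to the four diaryl ether oxygens because they bear no sp3 carbon; hydrolysis of the aryl borates under argon should free all thirteen phenols.

## Compound list

1 | 3,4,5-trimethoxyphenol | COc1cc(O)cc(OC)c1OC | starting material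
2 | 2-bromo-3,4,5-trimethoxybenzaldehyde | COc1cc(C=O)c(Br)c(OC)c1OC | starting material
3 | 3,4,5-trimethoxy-2-(3,4,5-trimethoxyphenoxy)benzaldehyde | COc1cc(C=O)c(Oc2cc(OC)c(OC)c(OC)c2)c(OC)c1OC | intermediate
4 | 3,4,5-trimethoxy-2-(3,4,5-trimethoxyphenoxy)phenyl formate | COc1cc(OC=O)c(Oc2cc(OC)c(OC)c(OC)c2)c(OC)c1OC | intermediate
5 | 3,4,5-trimethoxy-2-(3,4,5-trimethoxyphenoxy)phenol | COc1cc(O)c(Oc2cc(OC)c(OC)c(OC)c2)c(OC)c1OC | intermediate
6 | 3-bromo-4,5-dimethoxybenzaldehyde | COc1cc(C=O)cc(Br)c1OC | starting material
7 | 3,4-dimethoxy-5-[3,4,5-trimethoxy-2-(3,4,5-trimethoxyphenoxy)phenoxy]benzaldehyde | COc1cc(C=O)cc(Oc2cc(OC)c(OC)c(OC)c2Oc2cc(OC)c(OC)c(OC)c2)c1OC | intermediate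
8 | 3,4-dimethoxy-5-[3,4,5-trimethoxy-2-(3,4,5-trimethoxyphenoxy)phenoxy]phenyl formate | COc1cc(OC=O)cc(Oc2cc(OC)c(OC)c(OC)c2Oc2cc(OC)c(OC)c(OC)c2)c1OC | intermediate
9 | 3,4-dimethoxy-5-[3,4,5-trimethoxy-2-(3,4,5-trimethoxyphenoxy)phenoxy]phenol (ArCDE–OH) | COc1cc(O)cc(Oc2cc(OC)c(OC)c(OC)c2Oc2cc(OC)c(OC)c(OC)c2)c1OC | intermediate
10 | methyl bromoacetate | COC(=O)CBr | starting material
11 | methyl 2-(ArCDE-oxy)acetate | COC(=O)COc1cc(OC)c(OC)c(Oc2cc(OC)c(OC)c(OC)c2Oc2cc(OC)c(OC)c(OC)c2)c1 | intermediate
12 | 2-(ArCDE-oxy)acetic acid | OC(=O)COc1cc(OC)c(OC)c(Oc2cc(OC)c(OC)c(OC)c2Oc2cc(OC)c(OC)c(OC)c2)c1 | intermediate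
13 | 2,4,6-trimethoxyphenol | COc1cc(OC)c(O)c(OC)c1 | starting material
14 | trichloroethylene | ClC=C(Cl)Cl | starting material
15 | dichloroacetylene | ClC#CCl | intermediate
16 | 2-[(E)-1,2-dichloroethenyl]oxy-1,3,5-trimethoxybenzene | COc1cc(OC)c(O/C(Cl)=C\Cl)c(OC)c1 | intermediate
17 | 2-(chloroethynyloxy)-1,3,5-trimethoxybenzene | COc1cc(OC)c(OC#CCl)c(OC)c1 | intermediate
18 | [(2,4,6-trimethoxyphenoxy)ethynyl]lithium | [Li]C#COc1c(OC)cc(OC)cc1OC | intermediate
19 | 2-(ethynyloxy)-1,3,5-trimethoxybenzene (ArA–O–C≡CH) | C#COc1c(OC)cc(OC)cc1OC | intermediate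
20 | 2-(ArCDE-oxy)acetyl chloride | ClC(=O)COc1cc(OC)c(OC)c(Oc2cc(OC)c(OC)c(OC)c2Oc2cc(OC)c(OC)c(OC)c2)c1 | intermediate
21 | 2-(ArCDE-oxy)ethen-1-one (aryloxyketene) | O=C=COc1cc(OC)c(OC)c(Oc2cc(OC)c(OC)c(OC)c2Oc2cc(OC)c(OC)c(OC)c2)c1 | intermediate
22 | 4-(ArCDE-oxy)-3-(ArA-oxy)cyclobut-2-en-1-one, racemic | O=C1C=C(Oc2c(OC)cc(OC)cc2OC)C1Oc1cc(OC)c(OC)c(Oc2cc(OC)c(OC)c(OC)c2Oc2cc(OC)c(OC)c(OC)c2)c1 | intermediate
23 | ethoxyacetylene | CCOC#C | starting material
24 | (3Z)-3-(ArA-oxy)-4-(ArCDE-oxy)buta-1,3-dien-1-one (vinylketene) | O=C=C/C(Oc1c(OC)cc(OC)cc1OC)=C/Oc1cc(OC)c(OC)c(Oc2cc(OC)c(OC)c(OC)c2Oc2cc(OC)c(OC)c(OC)c2)c1 | intermediate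
25 | 3-ethoxy-4-[(Z)-1-(ArA-oxy)-2-(ArCDE-oxy)ethenyl]cyclobut-2-en-1-one, racemic | CCOC1=CC(=O)C1/C(Oc1c(OC)cc(OC)cc1OC)=C/Oc1cc(OC)c(OC)c(Oc2cc(OC)c(OC)c(OC)c2Oc2cc(OC)c(OC)c(OC)c2)c1 | intermediate
26 | (3E,5Z)-3-ethoxy-5-(ArA-oxy)-6-(ArCDE-oxy)hexa-1,3,5-trien-1-one (dienylketene) | O=C=C/C(OCC)=C\C(Oc1c(OC)cc(OC)cc1OC)=C\Oc1cc(OC)c(OC)c(Oc2cc(OC)c(OC)c(OC)c2Oc2cc(OC)c(OC)c(OC)c2)c1 | intermediate
27 | 3-ethoxy-5-(ArA-oxy)-6-(ArCDE-oxy)cyclohexa-2,4-dien-1-one, racemic | CCOC1=CC(=O)C(Oc2cc(OC)c(OC)c(Oc3cc(OC)c(OC)c(OC)c3Oc3cc(OC)c(OC)c(OC)c3)c2)C(Oc2c(OC)cc(OC)cc2OC)=C1 | intermediate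
28 | 5-ethoxy-2-(ArCDE-oxy)-3-(ArA-oxy)phenol | COc1cc(OC)c(Oc2cc(OCC)cc(O)c2Oc2cc(OC)c(OC)c(Oc3cc(OC)c(OC)c(OC)c3Oc3cc(OC)c(OC)c(OC)c3)c2)c(OC)c1 | intermediate
29 | pseudopentafuhalol D | Oc1cc(O)c(Oc2cc(O)cc(O)c2Oc2cc(O)c(O)c(Oc3cc(O)c(O)c(O)c3Oc3cc(O)c(O)c(O)c3)c2)c(O)c1 | target

## Step count and least certain steps

Total step count: 10. Longest linear sequence: 8 steps (1, 2, 3, 4, 5, 8, 9, 10).

Step 9 (key step). The most likely failure is inefficient capture of vinylketene 24 by 23: the two oxygen donors make this ketene a weaker electrophile than the alkyl-substituted vinylketenes usual in this benzannulation. Re-closure to 22, ketene oligomerisation, O-acylation of the product phenol by 24 (such esters would be cleaved afterwards with K2CO3 in MeOH), and loss of ethylene from 23 above about 100 °C then drain material. Addition–elimination at C3 of the vinylogous ester 22 with loss of the ring A phenoxide is a second risk. The fallback abandons the ring construction and sets out from 13 and 9. Copper-catalysed coupling of 13 with 2-bromo-4,6-dimethoxybenzaldehyde F1 should give 2,4-dimethoxy-6-(2,4,6-trimethoxyphenoxy)benzaldehyde F2. Baeyer–Villiger oxidation to the aryl formate F3 and methanolysis would give 2,4-dimethoxy-6-(2,4,6-trimethoxyphenoxy)phenol F4, the ring A–B phenol with its hydroxyl at B2. Phenol 9 is converted with Tf2O and pyridine into its aryl triflate F5. A palladium-catalysed C–O coupling of F4 with F5 (Pd(OAc)2, t-BuXPhos, K3PO4, toluene, 100 °C) would give the tridecamethyl ether F6, and BBr3 as in step 10 brings the route back at 29.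

Step 8. The most likely failure is dimerisation of ketene 21 before cycloaddition, because an aryl ynol ether is a weaker ketenophile than an alkyl one; polymerisation of 19 during the slow addition and displacement of the ring A phenoxide from 22 by amine or chloride are further risks. The fallback reaches the vinylketene without 19, 21 or 22 and sets out from 9 and 13. Alkylation of 9 with propargyl bromide (K2CO3, acetone) gives the aryl propargyl ether F7. Lithiation and trapping with methyl chloroformate give the ynoate methyl 4-(ArCDE-oxy)but-2-ynoate F8. Base-mediated conjugate addition of 13 (Cs2CO3, MeCN) gives methyl 3-(ArA-oxy)-4-(ArCDE-oxy)but-2-enoate F9 (either alkene geometry serves). Saponification gives the acid F10 and oxalyl chloride the acid chloride F11. 1,4-Dehydrochlorination of F11 with Et3N at room temperature in the presence of 23 generates a vinylketene of the constitution of 24, and warming as in step 9 should bring the route back at 28.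

Step 1. The most likely failure is slow substitution at a bromide flanked by formyl and methoxy groups, with hydrodebromination of 2 and base-induced loss of aldehyde taking over. The fallback reverses the polarity of the coupling: Chan–Lam coupling (Cu(OAc)2, pyridine, CH2Cl2, air, molecular sieves) of 2-hydroxy-3,4,5-trimethoxybenzaldehyde F12 with (3,4,5-trimethoxyphenyl)boronic acid F13, both purchasable, sets out from these two compounds and comes back to the route at 3.

Step 10. The most likely failures are incomplete cleavage of the twelve ethers, which would give inseparable partly alkylated polyphenols, oxidative degradation of the pyrogallol and hydroxyquinol rings during isolation, and acid-induced cleavage at the phloroglucinol-type ring A during the quench. The fallback sets out from 28: the crude product of the BBr3 treatment is acetylated without isolation (Ac2O, pyridine) to pseudopentafuhalol D tridecaacetate F14, which is stable to air and can be purified on silica. Acid-catalysed methanolysis (HCl in MeOH, argon) then comes back to the route at 29.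

## Further compounds

F1 | step 9 | 2-bromo-4,6-dimethoxybenzaldehyde | COc1cc(Br)c(C=O)c(OC)c1
F2 | step 9 | 2,4-dimethoxy-6-(2,4,6-trimethoxyphenoxy)benzaldehyde | COc1cc(OC)c(C=O)c(Oc2c(OC)cc(OC)cc2OC)c1
F3 | step 9 | 2,4-dimethoxy-6-(2,4,6-trimethoxyphenoxy)phenyl formate | COc1cc(OC)c(OC=O)c(Oc2c(OC)cc(OC)cc2OC)c1
F4 | step 9 | 2,4-dimethoxy-6-(2,4,6-trimethoxyphenoxy)phenol | COc1cc(OC)c(O)c(Oc2c(OC)cc(OC)cc2OC)c1
F5 | step 9 | ArCDE trifluoromethanesulfonate (triflate of 9) | COc1cc(OS(=O)(=O)C(F)(F)F)cc(Oc2cc(OC)c(OC)c(OC)c2Oc2cc(OC)c(OC)c(OC)c2)c1OC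
F6 | step 9 | pseudopentafuhalol D tridecamethyl ether | COc1cc(OC)c(Oc2cc(OC)cc(OC)c2Oc2cc(OC)c(OC)c(Oc3cc(OC)c(OC)c(OC)c3Oc3cc(OC)c(OC)c(OC)c3)c2)c(OC)c1
F7 | step 8 | ArCDE propargyl ether | C#CCOc1cc(OC)c(OC)c(Oc2cc(OC)c(OC)c(OC)c2Oc2cc(OC)c(OC)c(OC)c2)c1
F8 | step 8 | methyl 4-(ArCDE-oxy)but-2-ynoate | COC(=O)C#CCOc1cc(OC)c(OC)c(Oc2cc(OC)c(OC)c(OC)c2Oc2cc(OC)c(OC)c(OC)c2)c1
F9 | step 8 | methyl 3-(ArA-oxy)-4-(ArCDE-oxy)but-2-enoate (E/Z mixture) | COC(=O)C=C(COc1cc(OC)c(OC)c(Oc2cc(OC)c(OC)c(OC)c2Oc2cc(OC)c(OC)c(OC)c2)c1)Oc1c(OC)cc(OC)cc1OC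
F10 | step 8 | 3-(ArA-oxy)-4-(ArCDE-oxy)but-2-enoic acid (E/Z mixture) | OC(=O)C=C(COc1cc(OC)c(OC)c(Oc2cc(OC)c(OC)c(OC)c2Oc2cc(OC)c(OC)c(OC)c2)c1)Oc1c(OC)cc(OC)cc1OC
F11 | step 8 | 3-(ArA-oxy)-4-(ArCDE-oxy)but-2-enoyl chloride (E/Z mixture) | ClC(=O)C=C(COc1cc(OC)c(OC)c(Oc2cc(OC)c(OC)c(OC)c2Oc2cc(OC)c(OC)c(OC)c2)c1)Oc1c(OC)cc(OC)cc1OC
F12 | step 1 | 2-hydroxy-3,4,5-trimethoxybenzaldehyde | COc1cc(C=O)c(O)c(OC)c1OC
F13 | step 1 | (3,4,5-trimethoxyphenyl)boronic acid | COc1cc(B(O)O)cc(OC)c1OC
F14 | step 10 | pseudopentafuhalol D tridecaacetate | CC(=O)Oc1cc(OC(C)=O)c(Oc2cc(OC(C)=O)cc(OC(C)=O)c2Oc2cc(OC(C)=O)c(OC(C)=O)c(Oc3cc(OC(C)=O)c(OC(C)=O)c(OC(C)=O)c3Oc3cc(OC(C)=O)c(OC(C)=O)c(OC(C)=O)c3)c2)c(OC(C)=O)c1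
A1 | alternative 1 | 2-bromo-1,5-dimethoxy-3-(2,4,6-trimethoxyphenoxy)benzene | COc1cc(OC)c(Br)c(Oc2c(OC)cc(OC)cc2OC)c1
A2 | alternative 1 | pseudopentafuhalol D tridecamethyl ether | COc1cc(OC)c(Oc2cc(OC)cc(OC)c2Oc2cc(OC)c(OC)c(Oc3cc(OC)c(OC)c(OC)c3Oc3cc(OC)c(OC)c(OC)c3)c2)c(OC)c1
A3 | alternative 2 | 3,5-dimethoxy-2-(trimethylsilyl)phenyl trifluoromethanesulfonate | COc1cc(OC)c([Si](C)(C)C)c(OS(=O)(=O)C(F)(F)F)c1
A4 | alternative 2 | 3,5-dimethoxybenzyne | COC1=CC(OC)=CC#C1
A5 | alternative 2 | 2-iodo-1,5-dimethoxy-3-(2,4,6-trimethoxyphenoxy)benzene | COc1cc(OC)c(I)c(Oc2c(OC)cc(OC)cc2OC)c1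
A6 | alternative 3 | dimethyl 2-{3,5-dimethoxy-2-(ArCDE-oxy)phenoxy}malonate | COC(=O)C(Oc1cc(OC)cc(OC)c1Oc1cc(OC)c(OC)c(Oc2cc(OC)c(OC)c(OC)c2Oc2cc(OC)c(OC)c(OC)c2)c1)C(=O)OC
A7 | alternative 3 | dimethyl 5-{3,5-dimethoxy-2-(ArCDE-oxy)phenoxy}-2,4,6-trihydroxybenzene-1,3-dicarboxylate | COC(=O)c1c(O)c(C(=O)OC)c(O)c(Oc2cc(OC)cc(OC)c2Oc2cc(OC)c(OC)c(Oc3cc(OC)c(OC)c(OC)c3Oc3cc(OC)c(OC)c(OC)c3)c2)c1O
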